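## The problem

The target is an ent-labdane, (1R,4aS,5R,8aS)-1,4a-dimethyl-6-methylidene-5-[(3R)-3-methyl-5-{[(2R)-2-methylbutanoyl]oxy}pentyl]decahydronaphthalene-1-carboxylic acid. It is a trans-fused decalin (rings A and B) with a quaternary C4 carrying a methyl group and an axial carboxylic acid (C19), an angular methyl (C20) on quaternary C10, and an exocyclic methylidene at C8 (C17). C9 carries a chain C11–C16 whose C15 oxygen is acylated by (R)-2-methylbutanoic acid. Six stereocentres have to be set: C4, C5, C9 and C10 on the bicycle, C13 in the chain and C2' in the acyl group. The ring centres can be relayed: C4 can steer the face on which C10 is built, and the axial C20 methyl then sends reagents to the opposite face of C5 and C9, where both hydrogens sit in the target. C13 and C2' are too remote for control from the ring and must come from enantiopure building blocks. C19 and C20 are cis and 1,3-diaxial, so the C19 acid is crowded and needs a protecting group that resists hydride and organometallic reagents yet leaves without strong protic acid. The 8(17)-alkene moves into the ring under protic acid, the allylic C9 hydrogen is epimerisable whenever C11 is a carbonyl, and the 2-methylbutanoate is sensitive to base (C2'), hydride and organomagnesium reagents, so it must be attached late. The feature that opens a short route is that ring B bears its substituents on the contiguous atoms C8 (C17), C9 (C11) and C10 (C20): this is the pattern of a but-2-ynoate added across a diene C7=C6–C5=C10 anchored on ring A, the ynoate methyl becoming C17 and its ester carbon C11.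

## Retrosynthesis

**Acyl group and C19 protection.** Target 26 is traced to tert-butyl ester 24 (cut of the O–C(CH3)3 bond, through silyl ester 25), and 24 to alcohol 22 plus (R)-2-methylbutanoic acid 23 (cut of the C15–O acyl bond). Acylating next to last keeps the sensitive ester out of every hydride, amide-base and Grignard step; carrying it through the C11–C12 coupling is excluded by the organomagnesium reagent. Alcohol 22 has one stereocentre less and only robust functions. The forward steps must esterify without touching C2' and free the hindered C19 acid without protic acid.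

**C11–C12.** Alcohol 22 comes from its 4-methoxybenzyl ether 21, which is cut between C11 and C12 into tosylate 14 and Grignard reagent 20 (from bromide 19). A cut at C9–C11 would need a reactive centre on a ring carbon flanked by quaternary C10, and a cut at C12–C13 would put the C13 stereocentre on a reacting carbon. The C11–C12 cut keeps C13 one atom from the metal, where it is configurationally safe, and reduces the bicycle to a C16 unit with a one-carbon handle on C9. The forward reaction is an SN2 displacement at a hindered, β-branched primary carbon that must spare the tert-butyl ester; copper catalysis is chosen for it.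

**Side-chain fragment.** Bromide 19 goes back to alcohol 18, acid 17 and, through salt 16, to (S)-3-methyloxolan-2-one 15. The lactone already holds C12 (carbonyl), C13 with its methyl, C14 and C15 (ring O–CH2) in the right configuration. Opening it to the hydroxy carboxylate makes the two termini chemically different, so the C15 oxygen can be etherified before C12 is reduced; reduction to the diol first would leave two primary hydroxyls to be told apart.

**C9 and the 8(17)-alkene.** Tosylate 14 comes from alcohol 13 and this from the β,γ-unsaturated ester 12. Ester 12 is derived from the conjugated ester 10 through dienolate 11: no skeletal bond is cut, the double bond moves from C8=C9 to C8=C17 and a hydrogen is placed on C9. Methylenating a C8 ketone next to an epimerisable C9 is the obvious alternative; deconjugation instead derives the methylidene from a C8 methyl group, which is exactly what an alkyne cycloaddition delivers. The forward step needs deprotonation at C17 and not C7, and protonation of C9 trans to C20.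

**C5.** Ester 10 comes from diene diester 9 by adding hydrogen across C5=C6. This sets the trans ring fusion after the ring is made; the less substituted alkene must react, and from the face opposite C20.

**Ring B (key cut).** Adduct 9 is cut at C7–C8 and C9–C10 into diene 7 and methyl but-2-ynoate 8. No other cut of ring B removes all three contiguous substituents with one reagent, and it reduces the problem to a monocyclic ring A with a single stereocentre. The cycloaddition must be regioselective (ester carbon to C10) and face-selective under control of C4.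

**Ring A.** Diene 7 comes from enol triflate 6 (C5–C6 bond, Stille coupling), 6 from ketone 4 through enolate 5, 4 from keto ester 2 through enolate 3 (C10–C20 bond), and 2 from β-keto ester 1 (C4–methyl bond). Methylating C4 first, on achiral 1 under a chiral phase-transfer catalyst, avoids the matched/mismatched pairing that a racemic C10-methylated substrate would bring. The C10 methyl stereocentre introduced afterwards is erased when the enol triflate is formed.

## Roads not taken

**Alternative 1:** The cut is the transannular bond C5–C10 of a ten-membered ring. The precursor is cyclodecadiene A1, which holds a C1=C10 alkene, a C4=C5 enoate, the C8 ketal and the complete C9 side chain. With Fe(acac)3 and PhSiH3, hydrogen-atom transfer to C1 should give the tertiary C10 radical, which adds across the ring to C5 of the enoate (Giese-type) and gives trans-decalin A2.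
- Merits: both rings form at once, the trans fusion follows from the ring conformation, and the side chain is already in place, so no late coupling at hindered C11 is needed. In that respect it is better than the chosen plan.
- Weak points: A1 is a medium ring with two trans trisubstituted alkenes and a stereocentre, and its closure and alkene geometry are costly. The relation of C9 to C10 depends on which ring conformer cyclises. C4 still has to be methylated, and the C8 ketal must become a methylidene next to epimerisable C9.
- Comparison: the chosen plan answers with a much shorter assembly of the bicycle from two simple pieces and derives the methylidene from a methyl group. In exchange it accepts the late C11–C12 coupling.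

**Alternative 2:** The cut is C4–C5, with C19 tied back to C1 through oxygen. The precursor is δ-lactone A3. Its silyl ketene acetal should rearrange through a boat transition state (Ireland–Claisen ring contraction) to cyclohexene acid A4, forming C4–C5, the C1=C10 alkene and the free C19 acid.
- Merits: the quaternary C4 and C5 are set together by a well-understood pericyclic process with chirality transfer from one carbinol centre, and no asymmetric alkylation is needed. This C4/C5 relation is more securely controlled than the C4-to-C10 relay of the chosen plan.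
- Weak points: A4 is only ring A. Ring B, quaternary C10 (to be built on the C1=C10 alkene with control of the ring fusion), C9 and the 8(17)-alkene all remain, and chair/boat leakage would erode the diastereomeric purity.
- Comparison: the chosen plan makes ring B with its three contiguous substituents in one step and needs far fewer operations overall; what it gives up is the firmer stereocontrol at C4/C5.

**Alternative 3:** The cuts are C5–C10 and C8–C9. The precursor is acyclic trienoate A5, which on heating should undergo an intramolecular Diels–Alder reaction to octalin A6, closing rings A and B together.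
- Merits: C5, C9 and C10 are set in one step, the (E)-enoate geometry fixes C11 cis to C20 without a later protonation, and the tether enforces regiochemistry. In stereochemical economy this is the strongest of the four plans.
- Weak points: A5 requires an acyclic quaternary stereocentre C4 beside a fragile silyloxydiene and a long linear build-up. The β,β-disubstituted dienophile that must create quaternary C10 is sluggish. The C8 oxygen must afterwards be turned into a methylidene through a C8 ketone flanked by the C9 ester, an enolisable β-keto ester that resists olefination.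
- Comparison: the chosen plan has a cyclic, easily made C4 centre, commercial dienophile and direct access to the methylidene. It pays with a weaker facial bias in its cycloaddition.

Key step: step 5

Assumptions on the chemistry:
- tert-Butyl 2-oxocyclohexane-1-carboxylate (1) is taken as a commercial chemical.
- The phase-transfer catalyst antipode that delivers (R)-2 with methyl iodide is used; its sense of induction is assumed to parallel that known for larger alkyl halides.

## Route

Step 1
Reactants: 1 tert-butyl 2-oxocyclohexane-1-carboxylate
Product: 2 tert-butyl (1R)-1-methyl-2-oxocyclohexane-1-carboxylate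
Conditions: MeI, chiral C2-symmetric N-spiro binaphthyl-derived quaternary ammonium bromide (3,3'-diaryl, aryl = 3,5-bis(trifluoromethyl)phenyl; 1 mol%), CsOH·H2O, toluene, −40 °C
Reagents that add atoms: iodomethane, CI
Why: Asymmetric phase-transfer alkylation of a cyclic β-keto ester: the enolate is carried into toluene as a tight ion pair with the chiral ammonium cation, which shields one face, so methyl iodide should enter from the other and set the quaternary C4; the tert-butyl ester is the ester class on which this catalysis gives its best selectivity.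

Step 2
Reactants: 2 tert-butyl (1R)-1-methyl-2-oxocyclohexane-1-carboxylate
Product: 4 tert-butyl (1R)-1,3-dimethyl-2-oxocyclohexane-1-carboxylate (both C3 epimers), via lithium enolate 3 (not isolated)
Conditions: LiN(i-Pr)2, THF, −78 °C; MeI, −78 → 0 °C
Reagents that add atoms: iodomethane, CI
Why: Only C3 carries α-hydrogens, so the lithium enolate is regiodefined and its methylation installs the future C20; the new centre is formed without control, which is harmless because it becomes sp2 in the next step.

Step 3
Reactants: 4 tert-butyl (1R)-1,3-dimethyl-2-oxocyclohexane-1-carboxylate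
Product: 6 tert-butyl (1R)-1,3-dimethyl-2-(trifluoromethanesulfonyloxy)cyclohex-2-ene-1-carboxylate, via potassium enolate 5 (not isolated)
Conditions: KN(SiMe3)2, THF, −78 → 0 °C; PhNTf2, 0 °C → rt
Reagents that add atoms: N-phenylbis(trifluoromethanesulfonimide), O=S(=O)(N(c1ccccc1)S(=O)(=O)C(F)(F)F)C(F)(F)F
Why: Enolisation can only occur toward the methyl-bearing carbon, and O-sulfonylation of the tetrasubstituted enolate gives the enol triflate; this is the standard enol triflate synthesis, well known for 2,2,6-trisubstituted cyclohexanones.

Step 4
Reactants: 6 tert-butyl (1R)-1,3-dimethyl-2-(trifluoromethanesulfonyloxy)cyclohex-2-ene-1-carboxylate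
Product: 7 tert-butyl (1R)-2-ethenyl-1,3-dimethylcyclohex-2-ene-1-carboxylate
Conditions: CH2=CHSnBu3, Pd(PPh3)4 (5 mol%), LiCl, THF, 65 °C
Reagents that add atoms: tributyl(ethenyl)stannane, C=C[Sn](CCCC)(CCCC)CCCC
Why: Stille coupling: zerovalent palladium inserts into the C–OTf bond, chloride stabilises the vinylpalladium intermediate, the vinyl group is transferred from tin and reductive elimination forms C5–C6; hindered 2,6-disubstituted cyclohexenyl triflates are established partners.

Step 5
Reactants: 7 tert-butyl (1R)-2-ethenyl-1,3-dimethylcyclohex-2-ene-1-carboxylate; 8 methyl but-2-ynoate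
Product: 9 1-tert-butyl 5-methyl (1R,4aR)-1,4a,6-trimethyl-1,2,3,4,4a,7-hexahydronaphthalene-1,5-dicarboxylate
Conditions: neat 8 (8 equiv), 2,6-di-tert-butyl-4-methylphenol (2 mol%), sealed tube under argon, 150 °C
Reagents that add atoms: none
Why: A thermal, normal-electron-demand Diels–Alder reaction: the diene HOMO of 7 (largest coefficient at the unsubstituted terminus C7) and the LUMO of ynoate 8 (largest coefficient at the methyl-bearing β-carbon) combine in a concerted, asynchronous [4+2] transition state in which C7–C8 runs ahead of C9–C10. The closest known reaction type is the cycloaddition of 1-vinylcyclohexenes bearing a fully substituted diene terminus with acetylenic esters, the classical entry to drimane-type decalins. Ring B is closed by intermolecular [4+2] annulation, four of its atoms (C7, C6, C5, C10) coming from the diene and two (C8, C9) from the alkyne, and it should emerge as a cyclohexa-1,4-diene (C5=C6, C8=C9). The only new stereocentre is C10 and it is controlled by C4: in the reacting half-chair the ester, which has the smaller conformational demand, should stand pseudoaxial and the methyl pseudoequatorial, so that the ynoate adds to the face opposite the tert-butyl ester and C20 ends up cis to C19. Regioselectivity (ester carbon to C10) is secured by the polarisation of both partners, and there is no endo/exo question because the dienophile is an alkyne. The step also needs the cycloaddition to outrun [1,5]-hydrogen shift and polymerisation of the cis-substituted diene, for which a large excess of neat dienophile, a radical inhibitor and the lowest workable temperature are used.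

Step 6
Reactants: 9 1-tert-butyl 5-methyl (1R,4aR)-1,4a,6-trimethyl-1,2,3,4,4a,7-hexahydronaphthalene-1,5-dicarboxylate
Product: 10 1-tert-butyl 5-methyl (1R,4aR,8aS)-1,4a,6-trimethyl-1,2,3,4,4a,7,8,8a-octahydronaphthalene-1,5-dicarboxylate
Conditions: H2 (4 atm), 10% Pd/C, EtOAc, rt
Reagents that add atoms: none
Why: Heterogeneous catalytic hydrogenation: the trisubstituted C5=C6 alkene should add hydrogen syn from the face that carries only the C4 methyl, opposite C20 and the C19 ester, which sets H5 trans to C20; the tetrasubstituted, conjugated C8=C9 is too hindered to react.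

Step 7
Reactants: 10 1-tert-butyl 5-methyl (1R,4aR,8aS)-1,4a,6-trimethyl-1,2,3,4,4a,7,8,8a-octahydronaphthalene-1,5-dicarboxylate
Product: 12 1-tert-butyl 5-methyl (1R,4aR,5R,8aS)-1,4a-dimethyl-6-methylidenedecahydronaphthalene-1,5-dicarboxylate, via lithium dienolate 11 (not isolated)
Conditions: LiN(i-Pr)2, THF, −78 → −40 °C; AcOH, THF, −78 °C
Reagents that add atoms: none
Why: Deconjugative kinetic protonation of an extended ester enolate: the amide base should remove a proton from C17, the γ-carbon held cis to the ester carbonyl, and the cross-conjugated dienolate is protonated at the α-carbon C9 from the face opposite axial C20, which gives the 8(17)-methylidene and the equatorial C9 ester; the C19 ester has no α-hydrogen.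

Step 8
Reactants: 12 1-tert-butyl 5-methyl (1R,4aR,5R,8aS)-1,4a-dimethyl-6-methylidenedecahydronaphthalene-1,5-dicarboxylate
Product: 13 tert-butyl (1R,4aR,5R,8aS)-5-(hydroxymethyl)-1,4a-dimethyl-6-methylidenedecahydronaphthalene-1-carboxylate
Conditions: i-Bu2AlH (2.5 equiv), CH2Cl2, −78 → −20 °C; aq. potassium sodium tartrate
Reagents that add atoms: none
Why: Hydride reduction of the methyl ester to the primary alcohol; the axial tert-butyl ester on quaternary C4 is shielded on both the acyl and the alkyl side and should survive, and the non-basic conditions leave C9 untouched.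

Step 9
Reactants: 13 tert-butyl (1R,4aR,5R,8aS)-5-(hydroxymethyl)-1,4a-dimethyl-6-methylidenedecahydronaphthalene-1-carboxylate
Product: 14 tert-butyl (1R,4aR,5R,8aS)-1,4a-dimethyl-6-methylidene-5-{[(4-methylbenzenesulfonyl)oxy]methyl}decahydronaphthalene-1-carboxylate
Conditions: TsCl, pyridine, DMAP (cat.), CH2Cl2, 0 °C → rt
Reagents that add atoms: 4-methylbenzenesulfonyl chloride, Cc1ccc(S(=O)(=O)Cl)cc1
Why: Sulfonylation of a primary alcohol at oxygen; no stereocentre is involved.

Step 10
Reactants: 15 (3S)-3-methyloxolan-2-one
Product: 17 (2S)-4-[(4-methoxyphenyl)methoxy]-2-methylbutanoic acid, via potassium hydroxy carboxylate 16 (not isolated)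
Conditions: KOH, MeOH/H2O, rt, then evaporation to dryness; NaH, 4-MeOC6H4CH2Cl, n-Bu4NI (cat.), DMF, 0 °C → rt; aq. HCl to pH 3, 0 °C
Reagents that add atoms: potassium hydroxide, [K+].[OH-]; 4-methoxybenzyl chloride, COc1ccc(CCl)cc1
Why: Saponification opens the lactone, and Williamson etherification of the alkoxide, far more nucleophilic than the carboxylate, marks the C15 oxygen; the carboxylate α-hydrogen is not acidic under these conditions, so C13 should keep its configuration.

Step 11
Reactants: 17 (2S)-4-[(4-methoxyphenyl)methoxy]-2-methylbutanoic acid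
Product: 18 (2S)-4-[(4-methoxyphenyl)methoxy]-2-methylbutan-1-ol
Conditions: LiAlH4, THF, 0 °C → rt
Reagents that add atoms: none
Why: Hydride reduction of the carboxylic acid to the primary alcohol (C12); the benzylic ether is inert.

Step 12
Reactants: 18 (2S)-4-[(4-methoxyphenyl)methoxy]-2-methylbutan-1-ol
Product: 19 1-{[(3S)-4-bromo-3-methylbutoxy]methyl}-4-methoxybenzene
Conditions: CBr4, PPh3, CH2Cl2, 0 °C
Reagents that add atoms: carbon tetrabromide, BrC(Br)(Br)Br
Why: Appel reaction: the alkoxyphosphonium ion is displaced by bromide at the primary carbon under neutral conditions; the adjacent stereocentre is not touched.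

Step 13
Reactants: 19 1-{[(3S)-4-bromo-3-methylbutoxy]methyl}-4-methoxybenzene; 14 tert-butyl (1R,4aR,5R,8aS)-1,4a-dimethyl-6-methylidene-5-{[(4-methylbenzenesulfonyl)oxy]methyl}decahydronaphthalene-1-carboxylate
Product: 21 tert-butyl (1R,4aS,5R,8aS)-5-{(3R)-5-[(4-methoxyphenyl)methoxy]-3-methylpentyl}-1,4a-dimethyl-6-methylidenedecahydronaphthalene-1-carboxylate, via Grignard reagent 20 (not isolated)
Conditions: Mg, THF, 40 °C; then 14, Li2CuCl4 (5 mol%), THF, −20 → 0 °C
Reagents that add atoms: none
Why: Copper-catalysed alkyl–alkyl coupling of a primary Grignard reagent with a primary tosylate: the organocopper species formed in the flask should displace the tosylate at C11 by an SN2-type path, tolerating the hindered tert-butyl ester at low temperature; C13 lies β to magnesium and cannot epimerise.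

Step 14
Reactants: 21 tert-butyl (1R,4aS,5R,8aS)-5-{(3R)-5-[(4-methoxyphenyl)methoxy]-3-methylpentyl}-1,4a-dimethyl-6-methylidenedecahydronaphthalene-1-carboxylate
Product: 22 tert-butyl (1R,4aS,5R,8aS)-5-[(3R)-5-hydroxy-3-methylpentyl]-1,4a-dimethyl-6-methylidenedecahydronaphthalene-1-carboxylate
Conditions: DDQ, CH2Cl2/pH 7 phosphate buffer, 0 °C
Reagents that add atoms: none
Why: Oxidative cleavage of the 4-methoxybenzyl ether by hydride abstraction and hydrolysis of the oxocarbenium ion; the buffered, non-acidic medium should leave the 1,1-disubstituted alkene and the tert-butyl ester intact.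

Step 15
Reactants: 22 tert-butyl (1R,4aS,5R,8aS)-5-[(3R)-5-hydroxy-3-methylpentyl]-1,4a-dimethyl-6-methylidenedecahydronaphthalene-1-carboxylate; 23 (2R)-2-methylbutanoic acid
Product: 24 tert-butyl (1R,4aS,5R,8aS)-1,4a-dimethyl-6-methylidene-5-[(3R)-3-methyl-5-{[(2R)-2-methylbutanoyl]oxy}pentyl]decahydronaphthalene-1-carboxylate
Conditions: EDC·HCl, DMAP (cat.), CH2Cl2, 0 °C → rt
Reagents that add atoms: none
Why: Steglich esterification of a primary alcohol; a simple α-alkyl acid without further activating group should pass through the acylpyridinium stage without loss of configuration at C2'.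

Step 16
Reactants: 24 tert-butyl (1R,4aS,5R,8aS)-1,4a-dimethyl-6-methylidene-5-[(3R)-3-methyl-5-{[(2R)-2-methylbutanoyl]oxy}pentyl]decahydronaphthalene-1-carboxylate
Product: 26 (1R,4aS,5R,8aS)-1,4a-dimethyl-6-methylidene-5-[(3R)-3-methyl-5-{[(2R)-2-methylbutanoyl]oxy}pentyl]decahydronaphthalene-1-carboxylic acid, via trimethylsilyl ester 25 (not isolated)
Conditions: Me3SiOTf, 2,6-lutidine, CH2Cl2, 0 °C → rt; then pH 5 aqueous buffer, rt
Reagents that add atoms: none
Why: Silyl triflate-mediated tert-butyl ester cleavage: silylation of the carbonyl oxygen is followed by loss of the tert-butyl cation as 2-methylpropene, the excess lutidine keeps the medium free of protic acid so that the 8(17)-alkene should stay in place, and the silyl ester is hydrolysed on work-up; the primary alkyl ester at C15 does not ionise under these conditions.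

## Compound list

1 | tert-butyl 2-oxocyclohexane-1-carboxylate | O=C1CCCCC1C(=O)OC(C)(C)C | starting material
2 | tert-butyl (1R)-1-methyl-2-oxocyclohexane-1-carboxylate | O=C1CCCC[C@@]1(C)C(=O)OC(C)(C)C | intermediate
3 | lithium (6R)-6-(tert-butoxycarbonyl)-6-methylcyclohex-1-en-1-olate | [Li]OC1=CCCC[C@@]1(C)C(=O)OC(C)(C)C | intermediate
4 | tert-butyl (1R)-1,3-dimethyl-2-oxocyclohexane-1-carboxylate (both C3 epimers) | CC1CCC[C@@](C)(C(=O)OC(C)(C)C)C1=O | intermediate
5 | potassium (6R)-6-(tert-butoxycarbonyl)-2,6-dimethylcyclohex-1-en-1-olate | [K]OC1=C(C)CCC[C@@]1(C)C(=O)OC(C)(C)C | intermediate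
6 | tert-butyl (1R)-1,3-dimethyl-2-(trifluoromethanesulfonyloxy)cyclohex-2-ene-1-carboxylate | O=S(=O)(OC1=C(C)CCC[C@@]1(C)C(=O)OC(C)(C)C)C(F)(F)F | intermediate
7 | tert-butyl (1R)-2-ethenyl-1,3-dimethylcyclohex-2-ene-1-carboxylate | C=CC1=C(C)CCC[C@@]1(C)C(=O)OC(C)(C)C | intermediate
8 | methyl but-2-ynoate | CC#CC(=O)OC | starting material
9 | 1-tert-butyl 5-methyl (1R,4aR)-1,4a,6-trimethyl-1,2,3,4,4a,7-hexahydronaphthalene-1,5-dicarboxylate | CC1=C(C(=O)OC)[C@]2(C)CCC[C@@](C)(C(=O)OC(C)(C)C)C2=CC1 | intermediate
10 | 1-tert-butyl 5-methyl (1R,4aR,8aS)-1,4a,6-trimethyl-1,2,3,4,4a,7,8,8a-octahydronaphthalene-1,5-dicarboxylate | CC1=C(C(=O)OC)[C@]2(C)CCC[C@@](C)(C(=O)OC(C)(C)C)[C@H]2CC1 | intermediate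
11 | lithium dienolate of 10 (C17=C8–C9=C(OLi)OMe; ring centres as in 10) | C=C1CC[C@H]2[C@@](C)(CCC[C@@]2(C)C(=O)OC(C)(C)C)C1=C(OC)O[Li] | intermediate
12 | 1-tert-butyl 5-methyl (1R,4aR,5R,8aS)-1,4a-dimethyl-6-methylidenedecahydronaphthalene-1,5-dicarboxylate | C=C1CC[C@H]2[C@@](C)(CCC[C@@]2(C)C(=O)OC(C)(C)C)[C@@H]1C(=O)OC | intermediate
13 | tert-butyl (1R,4aR,5R,8aS)-5-(hydroxymethyl)-1,4a-dimethyl-6-methylidenedecahydronaphthalene-1-carboxylate | C=C1CC[C@H]2[C@@](C)(CCC[C@@]2(C)C(=O)OC(C)(C)C)[C@@H]1CO | intermediate
14 | tert-butyl (1R,4aR,5R,8aS)-1,4a-dimethyl-6-methylidene-5-{[(4-methylbenzenesulfonyl)oxy]methyl}decahydronaphthalene-1-carboxylate | C=C1CC[C@H]2[C@@](C)(CCC[C@@]2(C)C(=O)OC(C)(C)C)[C@@H]1COS(=O)(=O)c1ccc(C)cc1 | intermediate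
15 | (3S)-3-methyloxolan-2-one | C[C@H]1CCOC1=O | starting material
16 | potassium (2S)-4-hydroxy-2-methylbutanoate | C[C@@H](CCO)C(=O)[O-].[K+] | intermediate
17 | (2S)-4-[(4-methoxyphenyl)methoxy]-2-methylbutanoic acid | C[C@@H](CCOCc1ccc(OC)cc1)C(=O)O | intermediate
18 | (2S)-4-[(4-methoxyphenyl)methoxy]-2-methylbutan-1-ol | C[C@@H](CCOCc1ccc(OC)cc1)CO | intermediate
19 | 1-{[(3S)-4-bromo-3-methylbutoxy]methyl}-4-methoxybenzene | C[C@@H](CCOCc1ccc(OC)cc1)CBr | intermediate
20 | bromo{(2S)-4-[(4-methoxyphenyl)methoxy]-2-methylbutyl}magnesium | C[C@@H](CCOCc1ccc(OC)cc1)C[Mg]Br | intermediate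
21 | tert-butyl (1R,4aS,5R,8aS)-5-{(3R)-5-[(4-methoxyphenyl)methoxy]-3-methylpentyl}-1,4a-dimethyl-6-methylidenedecahydronaphthalene-1-carboxylate | C=C1CC[C@H]2[C@@](C)(CCC[C@@]2(C)C(=O)OC(C)(C)C)[C@@H]1CC[C@@H](C)CCOCc1ccc(OC)cc1 | intermediate
22 | tert-butyl (1R,4aS,5R,8aS)-5-[(3R)-5-hydroxy-3-methylpentyl]-1,4a-dimethyl-6-methylidenedecahydronaphthalene-1-carboxylate | C=C1CC[C@H]2[C@@](C)(CCC[C@@]2(C)C(=O)OC(C)(C)C)[C@@H]1CC[C@@H](C)CCO | intermediate
23 | (2R)-2-methylbutanoic acid | CC[C@@H](C)C(=O)O | starting material
24 | tert-butyl (1R,4aS,5R,8aS)-1,4a-dimethyl-6-methylidene-5-[(3R)-3-methyl-5-{[(2R)-2-methylbutanoyl]oxy}pentyl]decahydronaphthalene-1-carboxylate | C=C1CC[C@H]2[C@@](C)(CCC[C@@]2(C)C(=O)OC(C)(C)C)[C@@H]1CC[C@@H](C)CCOC(=O)[C@H](C)CC | intermediate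
25 | trimethylsilyl (1R,4aS,5R,8aS)-1,4a-dimethyl-6-methylidene-5-[(3R)-3-methyl-5-{[(2R)-2-methylbutanoyl]oxy}pentyl]decahydronaphthalene-1-carboxylate | C=C1CC[C@H]2[C@@](C)(CCC[C@@]2(C)C(=O)O[Si](C)(C)C)[C@@H]1CC[C@@H](C)CCOC(=O)[C@H](C)CC | intermediate
26 | (1R,4aS,5R,8aS)-1,4a-dimethyl-6-methylidene-5-[(3R)-3-methyl-5-{[(2R)-2-methylbutanoyl]oxy}pentyl]decahydronaphthalene-1-carboxylic acid | C=C1CC[C@H]2[C@@](C)(CCC[C@@]2(C)C(=O)O)[C@@H]1CC[C@@H](C)CCOC(=O)[C@H](C)CC | target

## Step count and least certain steps

Total: 16 steps. Longest linear sequence: 13 steps (steps 1–9 and 13–16); the side-chain fragment takes 3 steps (10–12).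

**Step 5 (key step).** Three processes may interfere.
- The diene carries a cis substituent (C20) on its reacting terminus and is twisted out of the cisoid form, so the cycloaddition may be slow enough for [1,5]-hydrogen shift, diene polymerisation or thermal loss of 2-methylpropene from the ester to compete.
- Facial selectivity may be only moderate, because the two C4 substituents differ little in effective size. The epimer at C10 would have to be removed by chromatography at 9 or 10.
- A minor regioisomer may form.

Fallback: starting from 7, the dienophile is changed to the more reactive but-2-ynal, which should add at much lower temperature (toluene, 80 °C, or Me2AlCl, CH2Cl2, −40 °C), where the energy difference between the two faces counts for more. This gives tert-butyl (1R,4aR)-5-formyl-1,4a,6-trimethyl-1,2,3,4,4a,7-hexahydronaphthalene-1-carboxylate F1. Chlorite oxidation (NaClO2, NaH2PO4, 2-methylbut-2-ene, t-BuOH/H2O) gives (5R,8aR)-5-(tert-butoxycarbonyl)-2,5,8a-trimethyl-3,5,6,7,8,8a-hexahydronaphthalene-1-carboxylic acid F2, and Me3SiCHN2 in toluene/MeOH returns to 9.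

**Step 1.** Methyl iodide is the smallest electrophile, and face discrimination within the ion pair may be lower than with benzylic halides, which would erode the enantiomeric purity of every later compound. Fallback: starting from 1, condensation with tert-butyl L-valinate gives tert-butyl N-[2-(tert-butoxycarbonyl)cyclohex-1-en-1-yl]-L-valinate F3. LiN(i-Pr)2 converts it into its N-lithio derivative F4, whose chelated structure is methylated on one face of the ring carbon to give tert-butyl N-[(2R)-2-(tert-butoxycarbonyl)-2-methylcyclohexylidene]-L-valinate F5. The solvent regime known to select the required face is used, or the D-amino ester. Mild aqueous acid hydrolyses the imine and returns to 2.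

**Step 6.** Hydrogen may be delivered in part to the wrong face (cis fusion) if the C19 ester guides the substrate onto the catalyst, or the alkene may migrate on palladium before it is reduced. Fallback: from 9 directly to 10 by hydrogen-atom-transfer hydrogenation (Mn(dpm)3, dpm = 2,2,6,6-tetramethylheptane-3,5-dionate, PhSiH3, t-BuOOH, i-PrOH). The tertiary C5 radical is quenched axially, the mode that favours trans-fused decalins with an angular methyl group; no new compound is involved.

**Step 7.** Deprotonation may occur partly at C7 (giving the endocyclic 7-ene) or be slow because the crowded ester is twisted out of conjugation, and some reconjugation may occur on quench. Fallback: from 10 directly to 12 by photochemical deconjugation (254 nm, Et2O, catalytic 1,2-dimethylimidazole). The excited enoate abstracts a γ-hydrogen from C17 through a six-membered transition state, which is only possible for the carbon cis to the carbonyl, and the dienol is protonated at C9; no new compound is involved.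

**Step 13.** Displacement at C11 is slowed by β-branching and the neighbouring quaternary C10, so elimination toward C9 or homocoupling and reduction of the Grignard reagent may take over. Fallback: a sulfone alkylation–desulfonylation in place of the organocopper coupling.
- Alcohol 13 is converted (I2, PPh3, imidazole) into tert-butyl (1R,4aR,5R,8aS)-5-(iodomethyl)-1,4a-dimethyl-6-methylidenedecahydronaphthalene-1-carboxylate F6.
- Bromide 19 is converted (PhSO2Na, DMF) into 1-{[(3S)-4-(benzenesulfonyl)-3-methylbutoxy]methyl}-4-methoxybenzene F7.
- n-BuLi in THF/DMPU at −78 °C gives the α-lithio sulfone F8, a soft and strongly nucleophilic carbanion, which is alkylated by F6 to tert-butyl (1R,4aS,5R,8aS)-5-{(3S)-2-(benzenesulfonyl)-5-[(4-methoxyphenyl)methoxy]-3-methylpentyl}-1,4a-dimethyl-6-methylidenedecahydronaphthalene-1-carboxylate F9 (both epimers at the sulfonyl carbon).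
- Reductive desulfonylation (Mg, MeOH) returns to 21.

**Step 16.** Silylation of the crowded C19 carbonyl may be slow, and forcing it may silylate or epimerise the side-chain ester or let traces of triflic acid move the alkene. Fallback: the order of the last two operations is reversed.
- Alcohol 22 is treated with Me3SiOTf and 2,6-lutidine under more forcing conditions, which are harmless at that stage, to give trimethylsilyl (1R,4aS,5R,8aS)-1,4a-dimethyl-6-methylidene-5-{(3R)-3-methyl-5-[(trimethylsilyl)oxy]pentyl}decahydronaphthalene-1-carboxylate F10.
- Buffered aqueous work-up gives (1R,4aS,5R,8aS)-5-[(3R)-5-hydroxy-3-methylpentyl]-1,4a-dimethyl-6-methylidenedecahydronaphthalene-1-carboxylic acid F11.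
- Acid 23 is converted with oxalyl chloride into (2R)-2-methylbutanoyl chloride F12, which in pyridine/CH2Cl2 at −20 °C acylates only the primary hydroxyl of F11, the hindered C19 acid being left free, and gives 26.

## Further compounds

F1 | step 5 | tert-butyl (1R,4aR)-5-formyl-1,4a,6-trimethyl-1,2,3,4,4a,7-hexahydronaphthalene-1-carboxylate | CC1=C(C=O)[C@]2(C)CCC[C@@](C)(C(=O)OC(C)(C)C)C2=CC1
F2 | step 5 | (5R,8aR)-5-(tert-butoxycarbonyl)-2,5,8a-trimethyl-3,5,6,7,8,8a-hexahydronaphthalene-1-carboxylic acid | CC1=C(C(=O)O)[C@]2(C)CCC[C@@](C)(C(=O)OC(C)(C)C)C2=CC1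
F3 | step 1 | tert-butyl N-[2-(tert-butoxycarbonyl)cyclohex-1-en-1-yl]-L-valinate | CC(C)[C@H](NC1=C(C(=O)OC(C)(C)C)CCCC1)C(=O)OC(C)(C)C
F4 | step 1 | N-lithio derivative of tert-butyl N-[2-(tert-butoxycarbonyl)cyclohex-1-en-1-yl]-L-valinate | CC(C)[C@H](N([Li])C1=C(C(=O)OC(C)(C)C)CCCC1)C(=O)OC(C)(C)C
F5 | step 1 | tert-butyl N-[(2R)-2-(tert-butoxycarbonyl)-2-methylcyclohexylidene]-L-valinate | CC(C)[C@H](N=C1CCCC[C@@]1(C)C(=O)OC(C)(C)C)C(=O)OC(C)(C)C
F0 | step 6 | none | none
F0 | step 7 | none | none
F6 | step 13 | tert-butyl (1R,4aR,5R,8aS)-5-(iodomethyl)-1,4a-dimethyl-6-methylidenedecahydronaphthalene-1-carboxylate | C=C1CC[C@H]2[C@@](C)(CCC[C@@]2(C)C(=O)OC(C)(C)C)[C@@H]1CI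
F7 | step 13 | 1-{[(3S)-4-(benzenesulfonyl)-3-methylbutoxy]methyl}-4-methoxybenzene | C[C@@H](CCOCc1ccc(OC)cc1)CS(=O)(=O)c1ccccc1
F8 | step 13 | α-lithio derivative of 1-{[(3S)-4-(benzenesulfonyl)-3-methylbutoxy]methyl}-4-methoxybenzene | C[C@@H](CCOCc1ccc(OC)cc1)C([Li])S(=O)(=O)c1ccccc1
F9 | step 13 | tert-butyl (1R,4aS,5R,8aS)-5-{(3S)-2-(benzenesulfonyl)-5-[(4-methoxyphenyl)methoxy]-3-methylpentyl}-1,4a-dimethyl-6-methylidenedecahydronaphthalene-1-carboxylate (both epimers at the sulfonyl carbon) | C=C1CC[C@H]2[C@@](C)(CCC[C@@]2(C)C(=O)OC(C)(C)C)[C@@H]1CC([C@@H](C)CCOCc1ccc(OC)cc1)S(=O)(=O)c1ccccc1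
F10 | step 16 | trimethylsilyl (1R,4aS,5R,8aS)-1,4a-dimethyl-6-methylidene-5-{(3R)-3-methyl-5-[(trimethylsilyl)oxy]pentyl}decahydronaphthalene-1-carboxylate | C=C1CC[C@H]2[C@@](C)(CCC[C@@]2(C)C(=O)O[Si](C)(C)C)[C@@H]1CC[C@@H](C)CCO[Si](C)(C)C
F11 | step 16 | (1R,4aS,5R,8aS)-5-[(3R)-5-hydroxy-3-methylpentyl]-1,4a-dimethyl-6-methylidenedecahydronaphthalene-1-carboxylic acid | C=C1CC[C@H]2[C@@](C)(CCC[C@@]2(C)C(=O)O)[C@@H]1CC[C@@H](C)CCO
F12 | step 16 | (2R)-2-methylbutanoyl chloride | CC[C@@H](C)C(Cl)=O
A1 | alternative 1 | tert-butyl cyclodeca-1,7-diene-1-carboxylate with 7-methyl, a 5,5-ethylenedioxy ketal and a 6-[(3R)-5-{[tert-butyl(dimethyl)silyl]oxy}-3-methylpentyl] group, both ring alkenes trans within the ring, C9 as in the target | C/C1=C\CC/C(C(=O)OC(C)(C)C)=C/CCC2(OCCO2)[C@H]1CC[C@@H](C)CCO[Si](C)(C)C(C)(C)C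
A2 | alternative 1 | trans-fused decalin tert-butyl ester with C8 ethylene ketal, C4 unmethylated (both C4 epimers), C5, C9, C10 and C13 as in the target, C15 tert-butyldimethylsilyl ether | O1CCOC12CC[C@H]3[C@@](C)(CCCC3C(=O)OC(C)(C)C)[C@@H]2CC[C@@H](C)CCO[Si](C)(C)C(C)(C)C
A3 | alternative 2 | (6S)-6-[(2E)-5-{[tert-butyl(dimethyl)silyl]oxy}pent-2-en-2-yl]-3-methyloxan-2-one (either C3 epimer) | CC1CC[C@H](OC1=O)/C(C)=C/CCO[Si](C)(C)C(C)(C)C
A4 | alternative 2 | (1R,2S)-2-(2-{[tert-butyl(dimethyl)silyl]oxy}ethyl)-1,3-dimethylcyclohex-3-ene-1-carboxylic acid | CC(C)(C)[Si](C)(C)OCC[C@H]1C(C)=CCC[C@@]1(C)C(=O)O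
A5 | alternative 3 | 1-tert-butyl 8-methyl (2R,6E)-2-[(1E,3E)-4-{[tert-butyl(dimethyl)silyl]oxy}buta-1,3-dien-1-yl]-2,6-dimethyloct-6-enedioate | COC(=O)/C=C(\C)CCC[C@@](C)(C(=O)OC(C)(C)C)/C=C/C=C/O[Si](C)(C)C(C)(C)C
A6 | alternative 3 | 1-tert-butyl 5-methyl 6-{[tert-butyl(dimethyl)silyl]oxy}-1,4a-dimethyl-1,2,3,4,4a,5,6,8a-octahydronaphthalene-1,5-dicarboxylate, trans-fused, C4, C5, C9 and C10 as in the target | CC(C)(C)[Si](C)(C)O[C@@H]1C=C[C@H]2[C@@](C)(CCC[C@@]2(C)C(=O)OC(C)(C)C)[C@@H]1C(=O)OC
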